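**Assumption:** the target has no stereocentre and no hindered axis, so it is achiral and no stereocontrol is needed; all five benzene rings are bought and only the four ether C–O bonds are built.

Ring letters: A = 2,4,6-trihydroxyphenyl end, then B, C, D, and E = 3,4,5-trihydroxyphenyl end (formula C30H22O16).

## Retrosynthetic overview

1. Target ⇐ twelve-fold O-demethylation of its dodecamethyl ether; no ring is formed at any stage.
2. A–O–B bond (last coupling): Ullmann C–O coupling of the ring A phenol with the bromide on ring B.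
3. C–O–D bond: Chan–Lam C–O coupling of the ring C phenol with a ring D boronic acid, leaving the ring B bromide untouched.
4. B–O–C bond (key, new): one-pot oxidative dearomatisation of the ring C phenol to a quinone monoacetal, then acid-catalysed SN2′ O-arylation of the ring B phenol, which regenerates the ring C phenol needed in line 3.
5. D–O–E bond (first): Ullmann C–O coupling, then sterically controlled C–H borylation of ring D. Order of bond formation: D–E, B–C, C–D, A–B.

## Route

**Step 1**
Reactants: 1 2,6-dimethoxyphenol (1.3 equiv); 2 5-bromo-1,2,3-trimethoxybenzene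
Product: 3 5-(2,6-dimethoxyphenoxy)-1,2,3-trimethoxybenzene
Conditions: CuI (10 mol%), picolinic acid (20 mol%), K3PO4 (2 equiv), DMSO, 90 °C, Ar
Reagents that add atoms: none
Why: Ullmann-type copper-catalysed diaryl ether synthesis; the picolinate-ligated monovalent copper phenoxide of the hindered, electron-rich phenol 1 couples with the unhindered aryl bromide 2, which is the pairing these conditions tolerate well.

**Step 2**
Reactants: 3 5-(2,6-dimethoxyphenoxy)-1,2,3-trimethoxybenzene
Product: 5 [3,5-dimethoxy-4-(3,4,5-trimethoxyphenoxy)phenyl]boronic acid, via pinacol boronate 4 (not isolated)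
Conditions: [Ir(OMe)(cod)]2 (1.5 mol%), 4,4′-di-tert-butyl-2,2′-bipyridine (3 mol%), B2pin2 (0.55 equiv), THF, 80 °C; then NaIO4 (3 equiv), 1 M aq. HCl, THF/H2O, rt
Reagents that add atoms: bis(pinacolato)diboron, CC1(C)OB(OC1(C)C)B1OC(C)(C)C(C)(C)O1; water, O
Why: Iridium-catalysed C–H borylation is sterically controlled, and the only C–H of 3 without an ortho substituent is the one para to the aryloxy group on ring D (both C–H bonds of ring E lie between two oxygens); periodate glycol cleavage of the pinacol then frees the boronic acid.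

**Step 3**
Reactants: 6 2,4-dimethoxyphenol (1.05 equiv); 7 4-bromo-2,6-dimethoxyphenol (2.0 equiv, excess recovered)
Product: 9 2-(4-bromo-2,6-dimethoxyphenoxy)-4,6-dimethoxyphenol, via quinone monoacetal 8 (not isolated)
Conditions: PhI(OAc)2 (1.0 equiv), MeOH, 0 °C, 20 min; evaporate and chase with toluene; then 7, (PhO)2P(O)OH (10 mol%), 5 Å molecular sieves, CH2Cl2, −40 to 0 °C
Reagents that add atoms: methanol, CO (gives the second acetal OMe of 8; either acetal OMe is lost again in the second stage)
Why: Proposed new method: trivalent-iodine dearomatisation of 6 gives quinone monoacetal 8, whose acetal is ionised by the phosphoric acid to a methoxy-stabilised cyclohexadienyl cation that the oxygen of 7 (ortho and para carbons blocked by OMe and Br, OH hydrogen-bonded to the phosphate counter-ion) attacks in SN2′ fashion at the unsubstituted carbon next to the carbonyl, after which loss of MeOH and tautomerisation to the phenol make the O-arylation irreversible; the closest known reaction type is the acid-promoted SN2′ coupling of quinone monoacetals with aromatic carbon nucleophiles, which has not been shown for a hindered phenol oxygen to form a diaryl ether.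

**Step 4**
Reactants: 9 2-(4-bromo-2,6-dimethoxyphenoxy)-4,6-dimethoxyphenol; 5 [3,5-dimethoxy-4-(3,4,5-trimethoxyphenoxy)phenyl]boronic acid (1.8 equiv)
Product: 10 5-bromo-2-{2-[3,5-dimethoxy-4-(3,4,5-trimethoxyphenoxy)phenoxy]-3,5-dimethoxyphenoxy}-1,3-dimethoxybenzene
Conditions: Cu(OAc)2 (0.3 equiv), pyridine (5 equiv), 4 Å molecular sieves, CH2Cl2, O2 (1 atm), rt, 48 h
Reagents that add atoms: none
Why: Chan–Lam oxidative C–O coupling; aryl transfer from boron to divalent copper, oxidation to an aryl(phenoxide) trivalent copper species and reductive elimination form the C–O–D bond at room temperature, where the Ar–Br bond on ring B is inert because no oxidative addition is involved.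

**Step 5**
Reactants: 10 bromo tetramer (named in step 4); 11 2,4,6-trimethoxyphenol (2.0 equiv)
Product: 12 2-{4-[2-(3,5-dimethoxy-4-(3,4,5-trimethoxyphenoxy)phenoxy)-3,5-dimethoxyphenoxy]-3,5-dimethoxyphenoxy}-1,3,5-trimethoxybenzene (dodecamethyl ether of the target)
Conditions: CuI (20 mol%), picolinic acid (40 mol%), K3PO4 (3 equiv), DMSO, 100 °C, Ar
Reagents that add atoms: none
Why: Ullmann-type copper-catalysed diaryl ether synthesis at the only C–Br bond of 10 (flanked by two C–H) with the hindered phenol 11 in excess; 10 carries no free OH or second halide, so no self-coupling is possible.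

**Step 6**
Reactants: 12 dodecamethyl ether (named in step 5)
Product: 14 2-{4-[2-(3,5-dihydroxy-4-(3,4,5-trihydroxyphenoxy)phenoxy)-3,5-dihydroxyphenoxy]-3,5-dihydroxyphenoxy}benzene-1,3,5-triol (target CNP0227069.0), via dodeca-O-dibromoboryl derivative 13 (not isolated)
Conditions: BBr3 (30 equiv, 1 M in CH2Cl2), CH2Cl2, −78 °C to rt, 24 h, Ar; then H2O, 0 °C; degassed solvents, Sephadex LH-20
Reagents that add atoms: none
Why: Lewis-acid ether cleavage; BBr3 binds each methoxy oxygen and bromide attacks the methyl carbon (SN2), so all twelve O–CH3 bonds break while the diaryl ether C–O bonds, which offer no sp3 carbon, stay intact, and hydrolysis of 13 frees the twelve phenols.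

## Compound list

1 | 2,6-dimethoxyphenol | COc1cccc(OC)c1O | starting material
2 | 5-bromo-1,2,3-trimethoxybenzene | COc1cc(Br)cc(OC)c1OC | starting material
3 | 5-(2,6-dimethoxyphenoxy)-1,2,3-trimethoxybenzene | COc1cccc(OC)c1Oc1cc(OC)c(OC)c(OC)c1 | intermediate
4 | 2-[3,5-dimethoxy-4-(3,4,5-trimethoxyphenoxy)phenyl]-4,4,5,5-tetramethyl-1,3,2-dioxaborolane | COc1cc(B2OC(C)(C)C(C)(C)O2)cc(OC)c1Oc1cc(OC)c(OC)c(OC)c1 | intermediate (not isolated)
5 | [3,5-dimethoxy-4-(3,4,5-trimethoxyphenoxy)phenyl]boronic acid | COc1cc(B(O)O)cc(OC)c1Oc1cc(OC)c(OC)c(OC)c1 | intermediate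
6 | 2,4-dimethoxyphenol | COc1ccc(O)c(OC)c1 | starting material
7 | 4-bromo-2,6-dimethoxyphenol | COc1cc(Br)cc(OC)c1O | starting material
8 | 2,4,4-trimethoxycyclohexa-2,5-dien-1-one | COC1=CC(OC)(OC)C=CC1=O | intermediate (not isolated)
9 | 2-(4-bromo-2,6-dimethoxyphenoxy)-4,6-dimethoxyphenol | COc1cc(OC)c(O)c(Oc2c(OC)cc(Br)cc2OC)c1 | intermediate
10 | 5-bromo-2-{2-[3,5-dimethoxy-4-(3,4,5-trimethoxyphenoxy)phenoxy]-3,5-dimethoxyphenoxy}-1,3-dimethoxybenzene | COc1cc(OC)c(Oc2cc(OC)c(Oc3cc(OC)c(OC)c(OC)c3)c(OC)c2)c(Oc2c(OC)cc(Br)cc2OC)c1 | intermediate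
11 | 2,4,6-trimethoxyphenol | COc1cc(OC)c(O)c(OC)c1 | starting material
12 | 2-{4-[2-(3,5-dimethoxy-4-(3,4,5-trimethoxyphenoxy)phenoxy)-3,5-dimethoxyphenoxy]-3,5-dimethoxyphenoxy}-1,3,5-trimethoxybenzene | COc1cc(OC)c(Oc2cc(OC)c(Oc3cc(OC)cc(OC)c3Oc3cc(OC)c(Oc4cc(OC)c(OC)c(OC)c4)c(OC)c3)c(OC)c2)c(OC)c1 | intermediate
13 | dodeca-O-dibromoboryl derivative of 14 (every OH as O–BBr2, idealised) | BrB(Br)Oc1cc(OB(Br)Br)c(Oc2cc(OB(Br)Br)c(Oc3cc(OB(Br)Br)cc(OB(Br)Br)c3Oc3cc(OB(Br)Br)c(Oc4cc(OB(Br)Br)c(OB(Br)Br)c(OB(Br)Br)c4)c(OB(Br)Br)c3)c(OB(Br)Br)c2)c(OB(Br)Br)c1 | intermediate (not isolated)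
14 | 2-{4-[2-(3,5-dihydroxy-4-(3,4,5-trihydroxyphenoxy)phenoxy)-3,5-dihydroxyphenoxy]-3,5-dihydroxyphenoxy}benzene-1,3,5-triol | Oc1cc(O)c(Oc2cc(O)c(Oc3cc(O)cc(O)c3Oc3cc(O)c(Oc4cc(O)c(O)c(O)c4)c(O)c3)c(O)c2)c(O)c1 | target

## Step count and risks

Total steps: 6. Longest linear sequence: 5 (steps 1, 2, 4, 5, 6).

**Step 3 (proposed new step).** The risks are C–C attack by the electron-rich rings (including the product's C–H between two OMe groups) and attack at the methoxy-bearing carbon. The fallback uses known chemistry and sets out from 7. SNAr of the phenoxide of 7 on 2-fluoro-4,6-dimethoxybenzaldehyde F1 (K2CO3, DMF, 120 °C) gives 2-(4-bromo-2,6-dimethoxyphenoxy)-4,6-dimethoxybenzaldehyde F2. Baeyer–Villiger (Dakin-type) oxidation with mCPBA in CH2Cl2 gives the aryl formate F3, which K2CO3 in MeOH cleaves to the phenol. The fallback comes back to the route at 9.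

**Step 4.** The phenol of 9 is di-ortho-substituted and easily oxidised by copper and oxygen, so the coupling may be slow or give quinone. The fallback sets out from 5 and replaces copper and oxygen by metal-free hypervalent-iodine arylation. Ipso-iododeboronation of 5 (NIS, MeCN, rt) gives 5-iodo-1,3-dimethoxy-2-(3,4,5-trimethoxyphenoxy)benzene F4. Oxidation with mCPBA and TsOH·H2O in MeCN followed by 1,3,5-trimethoxybenzene gives the aryl(2,4,6-trimethoxyphenyl)iodonium tosylate F5. The phenoxide of 9 (tBuOK, THF, rt to 40 °C) is arylated by F5; the electron-rich trimethoxyphenyl group stays on iodine and the bromide is untouched. The fallback comes back at 10.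

**Step 6.** Twelve-fold demethylation may stop short, and the free polyphenol is air-sensitive and hard to purify. The fallback sets out from 12 and uses a derivatise, purify, release detour. The crude product of the BBr3 cleavage is peracetylated (Ac2O, pyridine, DMAP cat., rt) to the dodecaacetate F6, which is stable and can be chromatographed on silica away from partly methylated material. Acid methanolysis (catalytic AcCl in MeOH, rt, Ar) then removes the acetates. The fallback comes back at 14.

## Further compounds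

F1 | step 3 | 2-fluoro-4,6-dimethoxybenzaldehyde (bought) | COc1cc(F)c(C=O)c(OC)c1
F2 | step 3 | 2-(4-bromo-2,6-dimethoxyphenoxy)-4,6-dimethoxybenzaldehyde | COc1cc(Oc2c(OC)cc(Br)cc2OC)c(C=O)c(OC)c1
F3 | step 3 | 2-(4-bromo-2,6-dimethoxyphenoxy)-4,6-dimethoxyphenyl formate | COc1cc(Oc2c(OC)cc(Br)cc2OC)c(OC=O)c(OC)c1
F4 | step 4 | 5-iodo-1,3-dimethoxy-2-(3,4,5-trimethoxyphenoxy)benzene | COc1cc(I)cc(OC)c1Oc1cc(OC)c(OC)c(OC)c1
F5 | step 4 | [3,5-dimethoxy-4-(3,4,5-trimethoxyphenoxy)phenyl](2,4,6-trimethoxyphenyl)iodonium tosylate | COc1cc(OC)c([I+]c2cc(OC)c(Oc3cc(OC)c(OC)c(OC)c3)c(OC)c2)c(OC)c1.Cc1ccc(S(=O)(=O)[O-])cc1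
F6 | step 6 | dodecaacetate of 14 | CC(=O)Oc1cc(OC(C)=O)c(Oc2cc(OC(C)=O)c(Oc3cc(OC(C)=O)cc(OC(C)=O)c3Oc3cc(OC(C)=O)c(Oc4cc(OC(C)=O)c(OC(C)=O)c(OC(C)=O)c4)c(OC(C)=O)c3)c(OC(C)=O)c2)c(OC(C)=O)c1
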